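**Retrosynthetic overview**
1. Feature: C3 of the furan ring is bonded to two aryl carbons (C3a of the benzo ring A and C1' of the pendant ring B), so it is a latent diaryl carbene (ketone) carbon. C2 and the first CH2 of the side chain map onto the two sp carbons of a terminal alkyne, and O1 is a phenol oxygen ortho to C3a.
2. Key disconnection: C2–C3 and O1–C2 are cut together, giving the N-tosylhydrazone of a 2-hydroxybenzophenone and silylated but-3-yn-1-ol. The furan is the only ring formed, and it closes in the key step.
3. The crowded C3–C1' bond is inherited from the benzophenone, made by Friedel–Crafts aroylation of 3,5-dimethoxytoluene, followed by chelation-controlled BCl3 release of the ortho phenol.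
4. The aroyl partner comes from 3,5-dimethoxy-4-methylbenzoic acid by ring bromination and Suzuki–Miyaura methylation.
5. End game: desilylation, oxidation of CH2OH to CO2H, BBr3 cleavage of three aryl methyl ethers, Fischer esterification.

Key step: step 10

Assumption: the C3–C1' aryl–furan axis is treated as stereochemically undefined, since the target is drawn without axial configuration, so no step has to control it.

**Step 1**
Reactants: 1 3,5-dimethoxy-4-methylbenzoic acid
Product: 2 methyl 3,5-dimethoxy-4-methylbenzoate
Conditions: MeOH, H2SO4 (cat.), reflux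
Reagents that add atoms: methanol, CO
Why: Fischer esterification of an unhindered benzoic acid in excess methanol protects the acid for the cross-coupling that follows.

**Step 2**
Reactants: 2 methyl 3,5-dimethoxy-4-methylbenzoate
Product: 3 methyl 2-bromo-3,5-dimethoxy-4-methylbenzoate
Conditions: NBS (1.05 equiv), MeCN, 0 °C to rt, dark
Reagents that add atoms: N-bromosuccinimide, O=C1CCC(=O)N1Br
Why: Electrophilic aromatic bromination can only occur at the two equivalent free ring positions, each ortho to one methoxy group and para to the other, and the polar non-radical medium should suppress benzylic bromination.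

**Step 3**
Reactants: 3 methyl 2-bromo-3,5-dimethoxy-4-methylbenzoate
Product: 4 methyl 3,5-dimethoxy-2,4-dimethylbenzoate
Conditions: MeB(OH)2 (3 equiv), Pd(OAc)2 (5 mol%), SPhos (10 mol%), K3PO4 (3 equiv), toluene/H2O, 100 °C
Reagents that add atoms: methylboronic acid, CB(O)O
Why: Suzuki–Miyaura methylation, in which the bulky electron-rich biarylphosphine should allow oxidative addition at the doubly ortho-substituted bromide, and the methyl group cannot undergo β-hydride elimination.

**Step 4**
Reactants: 4 methyl 3,5-dimethoxy-2,4-dimethylbenzoate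
Product: 5 3,5-dimethoxy-2,4-dimethylbenzoic acid
Conditions: LiOH (5 equiv), THF/MeOH/H2O, 60 °C; then aq. HCl
Reagents that add atoms: lithium hydroxide, [Li+].[OH-]
Why: Saponification by acyl–oxygen cleavage should proceed with warming despite the single ortho methyl group, and the aryl methyl ethers are inert to hydroxide.

**Step 5**
Reactants: 5 3,5-dimethoxy-2,4-dimethylbenzoic acid
Product: 6 3,5-dimethoxy-2,4-dimethylbenzoyl chloride
Conditions: (COCl)2 (1.5 equiv), DMF (cat.), CH2Cl2, 0 °C to rt; evaporate
Reagents that add atoms: oxalyl chloride, O=C(Cl)C(=O)Cl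
Why: Acid chloride formation through the Vilsmeier-type chloroiminium catalyst gives only gaseous by-products, so the crude chloride can be used directly.

**Step 6**
Reactants: 6 3,5-dimethoxy-2,4-dimethylbenzoyl chloride; 7 3,5-dimethoxytoluene
Product: 8 (2,4-dimethoxy-6-methylphenyl)(3,5-dimethoxy-2,4-dimethylphenyl)methanone
Conditions: AlCl3 (1.2 equiv), CH2Cl2, −10 to 0 °C; ice/aq. HCl
Reagents that add atoms: none
Why: Friedel–Crafts acylation, in which the acylium ion should attack C2 of 3,5-dimethoxytoluene (para to one methoxy group, ortho to the other and to the methyl), the usual site of acylation and formylation of this arene, and the low temperature limits ether cleavage by AlCl3.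

**Step 7**
Reactants: 8 (2,4-dimethoxy-6-methylphenyl)(3,5-dimethoxy-2,4-dimethylphenyl)methanone
Product: 9 (3,5-dimethoxy-2,4-dimethylphenyl)(2-hydroxy-4-methoxy-6-methylphenyl)methanone
Conditions: BCl3 (1.5 equiv), CH2Cl2, −78 to 0 °C; aq. work-up
Reagents that add atoms: none
Why: Chelation-controlled demethylation, in which boron bridges the ketone oxygen and the ortho methoxy oxygen in a six-membered chelate and chloride removes that methyl group, while the para methoxy group of ring A and the two methoxy groups of ring B have no carbonyl neighbour and should remain.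

**Step 8**
Reactants: 9 (3,5-dimethoxy-2,4-dimethylphenyl)(2-hydroxy-4-methoxy-6-methylphenyl)methanone
Product: 10 N'-[(3,5-dimethoxy-2,4-dimethylphenyl)(2-hydroxy-4-methoxy-6-methylphenyl)methylidene]-4-methylbenzenesulfonohydrazide (mixture of C=N isomers, both usable)
Conditions: TsNHNH2 (3 equiv), HCl (cat.), EtOH, 80 °C, sealed tube, prolonged heating
Reagents that add atoms: 4-methylbenzenesulfonohydrazide, Cc1ccc(cc1)S(=O)(=O)NN
Why: Acid-catalysed condensation of a ketone with a sulfonyl hydrazide, driven by excess reagent and long heating because the carbonyl is flanked by three ortho substituents, with the ortho hydroxyl group assisting as an internal hydrogen-bond donor.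

**Step 9**
Reactants: 11 but-3-yn-1-ol
Product: 12 tert-butyl(but-3-yn-1-yloxy)dimethylsilane
Conditions: TBSCl (1.1 equiv), imidazole (2 equiv), CH2Cl2, 0 °C to rt
Reagents that add atoms: tert-butyldimethylsilyl chloride, CC(C)(C)[Si](C)(C)Cl
Why: Imidazole-mediated silylation of a primary alcohol masks the O–H group, which would otherwise compete for the carbene, and leaves the terminal alkyne free.

**Step 10**
Reactants: 10 N'-[(3,5-dimethoxy-2,4-dimethylphenyl)(2-hydroxy-4-methoxy-6-methylphenyl)methylidene]-4-methylbenzenesulfonohydrazide; 12 tert-butyl(but-3-yn-1-yloxy)dimethylsilane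
Product: 15 tert-butyl-[3-[3-(3,5-dimethoxy-2,4-dimethylphenyl)-6-methoxy-4-methyl-1-benzofuran-2-yl]propoxy]dimethylsilane, via diaryldiazomethane 13 (not isolated), via 1,1-diarylallene 14 (not isolated)
Conditions: CuBr (10 mol%), Cs2CO3 (3 equiv), 12 (3 equiv), MeCN, 100 °C, sealed tube, argon
Reagents that add atoms: none
Why: Cs2CO3 deprotonates the phenol and the sulfonamide N–H of 10, and at 100 °C the salt loses sulfinate (Bamford–Stevens) to release diazo compound 13 slowly; the copper acetylide formed from 12 and CuBr (monovalent copper) traps 13 as a copper carbene with loss of N2, the alkynyl group migrates from copper to the carbene carbon (C2–C3 bond), and protonation gives allene 14. The ortho phenoxide then adds in the plane of ring A to the central sp carbon of the allene, a 5-exo closure at a digonal carbon that consumes the distal C=C (O1–C2 bond), and protonation at the former internal alkyne carbon leaves the aromatic furan with CH2 as the first chain atom; the isomeric propargyl form would close 5-exo-dig to the same furan after tautomerisation. The closest known reaction type is the CuBr/Cs2CO3 coupling of N-tosylhydrazones of 2-hydroxyaryl aldehydes and ketones with terminal alkynes to 2-substituted benzofurans, together with the copper-catalysed coupling of diaryldiazomethanes with terminal alkynes to aryl allenes. No stereocentre is formed, and the allene axis of 14 disappears on aromatisation. The step needs chemoselectivity for carbene–acetylide coupling over azine formation, O–H insertion and alkyne homocoupling, which slow thermal release of 13, excess 12, exclusion of air and the shielding of the diazo carbon by the ortho groups of rings A and B should favour. Five-ring over six-ring oxycyclisation (benzofuran rather than 2H-chromene) should follow from the basic medium, in which the phenoxide attacks the central allene carbon rather than the distal one.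

**Step 11**
Reactants: 15 tert-butyl-[3-[3-(3,5-dimethoxy-2,4-dimethylphenyl)-6-methoxy-4-methyl-1-benzofuran-2-yl]propoxy]dimethylsilane
Product: 16 3-[3-(3,5-dimethoxy-2,4-dimethylphenyl)-6-methoxy-4-methyl-1-benzofuran-2-yl]propan-1-ol
Conditions: TBAF (1.2 equiv), THF, 0 °C to rt
Reagents that add atoms: none
Why: Fluoride-induced desilylation is driven by the strong Si–F bond and touches neither the aryl methyl ethers nor the benzofuran.

**Step 12**
Reactants: 16 3-[3-(3,5-dimethoxy-2,4-dimethylphenyl)-6-methoxy-4-methyl-1-benzofuran-2-yl]propan-1-ol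
Product: 17 3-[3-(3,5-dimethoxy-2,4-dimethylphenyl)-6-methoxy-4-methyl-1-benzofuran-2-yl]propanoic acid
Conditions: TEMPO (0.2 equiv), PhI(OAc)2 (2.5 equiv), MeCN/H2O, rt
Reagents that add atoms: water, O
Why: Oxoammonium-mediated (TEMPO) oxidation takes the primary alcohol to the aldehyde and, through its hydrate, on to the acid, under halogen-free conditions that should spare the electron-rich arenes and the fully substituted furan double bond.

**Step 13**
Reactants: 17 3-[3-(3,5-dimethoxy-2,4-dimethylphenyl)-6-methoxy-4-methyl-1-benzofuran-2-yl]propanoic acid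
Product: 18 3-[3-(3,5-dihydroxy-2,4-dimethylphenyl)-6-hydroxy-4-methyl-1-benzofuran-2-yl]propanoic acid
Conditions: BBr3 (8 equiv), CH2Cl2, −78 °C to rt; ice-water quench
Reagents that add atoms: none
Why: Lewis-acid ether cleavage, in which BBr3 coordinates each methoxy oxygen and bromide removes the methyl group by SN2, while the carboxyl group is held as an acyloxyborane that hydrolysis returns and the 2,3-disubstituted benzofuran should tolerate the reagent below room temperature.

**Step 14**
Reactants: 18 3-[3-(3,5-dihydroxy-2,4-dimethylphenyl)-6-hydroxy-4-methyl-1-benzofuran-2-yl]propanoic acid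
Product: 19 Talarominine A, methyl 3-[3-(3,5-dihydroxy-2,4-dimethylphenyl)-6-hydroxy-4-methyl-1-benzofuran-2-yl]propanoate
Conditions: HCl (ca. 1 M) in MeOH, rt to 40 °C
Reagents that add atoms: methanol, CO
Why: Fischer esterification converts only the aliphatic carboxylic acid, because phenols are not alkylated by methanolic HCl.

**Compound list**
1 | 3,5-dimethoxy-4-methylbenzoic acid | COc1cc(C(=O)O)cc(OC)c1C | starting material
2 | methyl 3,5-dimethoxy-4-methylbenzoate | COC(=O)c1cc(OC)c(C)c(OC)c1 | intermediate
3 | methyl 2-bromo-3,5-dimethoxy-4-methylbenzoate | COC(=O)c1cc(OC)c(C)c(OC)c1Br | intermediate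
4 | methyl 3,5-dimethoxy-2,4-dimethylbenzoate | COC(=O)c1cc(OC)c(C)c(OC)c1C | intermediate
5 | 3,5-dimethoxy-2,4-dimethylbenzoic acid | OC(=O)c1cc(OC)c(C)c(OC)c1C | intermediate
6 | 3,5-dimethoxy-2,4-dimethylbenzoyl chloride | ClC(=O)c1cc(OC)c(C)c(OC)c1C | intermediate
7 | 3,5-dimethoxytoluene | COc1cc(C)cc(OC)c1 | starting material
8 | (2,4-dimethoxy-6-methylphenyl)(3,5-dimethoxy-2,4-dimethylphenyl)methanone | COc1cc(C)c(C(=O)c2cc(OC)c(C)c(OC)c2C)c(OC)c1 | intermediate
9 | (3,5-dimethoxy-2,4-dimethylphenyl)(2-hydroxy-4-methoxy-6-methylphenyl)methanone | COc1cc(C)c(C(=O)c2cc(OC)c(C)c(OC)c2C)c(O)c1 | intermediate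
10 | N'-[(3,5-dimethoxy-2,4-dimethylphenyl)(2-hydroxy-4-methoxy-6-methylphenyl)methylidene]-4-methylbenzenesulfonohydrazide (C=N isomer mixture) | COc1cc(C)c(C(=NNS(=O)(=O)c2ccc(C)cc2)c2cc(OC)c(C)c(OC)c2C)c(O)c1 | intermediate
11 | but-3-yn-1-ol | C#CCCO | starting material
12 | tert-butyl(but-3-yn-1-yloxy)dimethylsilane | C#CCCO[Si](C)(C)C(C)(C)C | intermediate
13 | 2-[diazo(3,5-dimethoxy-2,4-dimethylphenyl)methyl]-5-methoxy-3-methylphenol (not isolated) | COc1cc(C)c(C(=[N+]=[N-])c2cc(OC)c(C)c(OC)c2C)c(O)c1 | intermediate
14 | 2-[5-(tert-butyldimethylsilyloxy)-1-(3,5-dimethoxy-2,4-dimethylphenyl)penta-1,2-dien-1-yl]-5-methoxy-3-methylphenol (racemic allene, not isolated) | COc1cc(C)c(C(=C=CCCO[Si](C)(C)C(C)(C)C)c2cc(OC)c(C)c(OC)c2C)c(O)c1 | intermediate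
15 | tert-butyl-[3-[3-(3,5-dimethoxy-2,4-dimethylphenyl)-6-methoxy-4-methyl-1-benzofuran-2-yl]propoxy]dimethylsilane | CC(C)(C)[Si](C)(C)OCCCc1oc2cc(OC)cc(C)c2c1-c1cc(OC)c(C)c(OC)c1C | intermediate
16 | 3-[3-(3,5-dimethoxy-2,4-dimethylphenyl)-6-methoxy-4-methyl-1-benzofuran-2-yl]propan-1-ol | OCCCc1oc2cc(OC)cc(C)c2c1-c1cc(OC)c(C)c(OC)c1C | intermediate
17 | 3-[3-(3,5-dimethoxy-2,4-dimethylphenyl)-6-methoxy-4-methyl-1-benzofuran-2-yl]propanoic acid | OC(=O)CCc1oc2cc(OC)cc(C)c2c1-c1cc(OC)c(C)c(OC)c1C | intermediate
18 | 3-[3-(3,5-dihydroxy-2,4-dimethylphenyl)-6-hydroxy-4-methyl-1-benzofuran-2-yl]propanoic acid | OC(=O)CCc1oc2cc(O)cc(C)c2c1-c1cc(O)c(C)c(O)c1C | intermediate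
19 | Talarominine A, methyl 3-[3-(3,5-dihydroxy-2,4-dimethylphenyl)-6-hydroxy-4-methyl-1-benzofuran-2-yl]propanoate | COC(=O)CCc1oc2cc(O)cc(C)c2c1-c1cc(O)c(C)c(O)c1C | target

**Step count**
Total steps: 14. Longest linear sequence: 13 (steps 1–8 and 10–14); step 9 is a one-step side branch.

**Steps most likely to fail**

1. Step 10. The shielded diaryl diazo compound may be captured too slowly by the copper acetylide, so that azine formation, carbene O–H insertion or reduction of the diazo carbon take over, or the alkyne may be lost to oxidative homocoupling. Fallback, from 9 back to 17: the phenol of 9 would be acylated with methyl 4-chloro-4-oxobutanoate (Et3N, DMAP, CH2Cl2) to methyl 2-(3,5-dimethoxy-2,4-dimethylbenzoyl)-5-methoxy-3-methylphenyl butanedioate F1. Intramolecular reductive keto–ester coupling with low-valent titanium (TiCl3, Zn, DME, reflux; McMurry-type benzofuran synthesis) would then form the C2=C3 bond between the ketone carbon and the aryl ester carbon, giving methyl 3-[3-(3,5-dimethoxy-2,4-dimethylphenyl)-6-methoxy-4-methyl-1-benzofuran-2-yl]propanoate F2. Saponification (LiOH, THF/H2O) would return to the route at acid 17.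

2. Step 8. Condensation at a carbonyl flanked by three ortho substituents may stall, while the sulfonyl hydrazide decomposes on long heating in acid. Fallback, from 9 back to 10: the smaller and more nucleophilic hydrazine (N2H4·H2O, n-butanol, 120 °C) would give the N-unsubstituted hydrazone 2-[(3,5-dimethoxy-2,4-dimethylphenyl)(hydrazinylidene)methyl]-5-methoxy-3-methylphenol F3. Its NH2 group would then be sulfonylated with TsCl (pyridine, CH2Cl2, 0 °C), in preference to the hindered hydrogen-bonded phenol, to rejoin the route at 10.

3. Step 6. Acylation may compete at C4 of 3,5-dimethoxytoluene, between the two methoxy groups, and AlCl3 may cleave ethers before the acylation is complete. Fallback, from 7 and 6 back to 8: 7 would be brominated (NBS, MeCN, 0 °C) to 2-bromo-1,5-dimethoxy-3-methylbenzene F4, and 6 would be converted (MeNHOMe·HCl, Et3N, CH2Cl2) to the Weinreb amide N,3,5-trimethoxy-N,2,4-trimethylbenzamide F5. Bromine–lithium exchange on F4 (n-BuLi, THF, −78 °C) would give (2,4-dimethoxy-6-methylphenyl)lithium F6, which would add to F5 and give ketone 8 on aqueous work-up, with the site of C–C bond formation fixed by the bromide.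

**Further compounds**
F1 | step 10 | methyl 2-(3,5-dimethoxy-2,4-dimethylbenzoyl)-5-methoxy-3-methylphenyl butanedioate | COC(=O)CCC(=O)Oc1cc(OC)cc(C)c1C(=O)c1cc(OC)c(C)c(OC)c1C
F2 | step 10 | methyl 3-[3-(3,5-dimethoxy-2,4-dimethylphenyl)-6-methoxy-4-methyl-1-benzofuran-2-yl]propanoate | COC(=O)CCc1oc2cc(OC)cc(C)c2c1-c1cc(OC)c(C)c(OC)c1C
F3 | step 8 | 2-[(3,5-dimethoxy-2,4-dimethylphenyl)(hydrazinylidene)methyl]-5-methoxy-3-methylphenol | COc1cc(C)c(C(=NN)c2cc(OC)c(C)c(OC)c2C)c(O)c1
F4 | step 6 | 2-bromo-1,5-dimethoxy-3-methylbenzene | COc1cc(C)c(Br)c(OC)c1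
F5 | step 6 | N,3,5-trimethoxy-N,2,4-trimethylbenzamide | CON(C)C(=O)c1cc(OC)c(C)c(OC)c1C
F6 | step 6 | (2,4-dimethoxy-6-methylphenyl)lithium | [Li]c1c(C)cc(OC)cc1OC
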